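A leftover opens this: in the epsilon run at 60.0 min, target and substrate leave 48.0% of the charge unaccounted, more than the catalyst charge, which is 23.7% of the substrate charged.

the same everywhere: substrate 0.30 M

|  | partner | free catalyst | remark | time |
|---|---|---|---|---|
| alpha | 0.39 M | 7.8 mM | run made earlier |  |
| epsilon | 0.39 M | 71 mM | run made earlier |  |
| ash | 0.390 M | 10 mM |  | 2.0 h |
| alder | 0.390 M | 20 mM |  | 2.0 h |
| elm | 0.390 M | 40 mM |  | 2.0 h |
| oak | 0.390 M | 80 mM |  | 2.0 h |

| run | time / min | target / % | substrate / % |
|---|---|---|---|
| alpha | 5.00 | 1 | 96 |
| alpha | 10.0 | 2 | 99 |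
| alpha | 15.0 | 4 | 95 |
| alpha | 30.0 | 4 | 90 |
| alpha | 60.0 | 10 | 86 |
| epsilon | 5.00 | 6 | 78 |
| epsilon | 10.0 | 15 | 67 |
| epsilon | 15.0 | 23 | 62 |
| epsilon | 30.0 | 38 | 36 |
| epsilon | 60.0 | 42 | 10 |

(readings scatter by 1.5 percentage points)

* [target] at the end for ash, alder, elm, oak, in this order
* how that number moves from the first to the last of them (rises all the way / falls all the way / hardly changes / falls, then rises / rises, then falls)

- steps under discussion: substrate + free catalyst <-> catalyst intermediate A; partner + catalyst intermediate A -> catalyst intermediate B; catalyst intermediate B <-> released group + catalyst intermediate C; catalyst intermediate C <-> free catalyst + target; target <-> isomer of the product; partner -> decomposed reagent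
- "hardly changes" means that all values lie within two and a half points (for a concentration: within two and a half percent of the largest)

So we take target to drain into the isomer of the product. Between 30.0 min and 60.0 min of the epsilon run the shortfall grows by 22 percentage points over a mean target of 40.0%, which reads as a drain constant k_d of 0.0183 min⁻¹. Over the first 30.0 min of the epsilon run, substrate reads as falling with a pseudo-first-order constant k_s of 0.0341 min⁻¹, which we scale with the catalyst charge.

Our number is Λ, for ash 0.262: the constant of substrate's entry at that catalyst charge over the drain constant. For alder, elm and oak it reads 0.523, 1.05 and 2.09. Taking k_d as free of the catalyst, the four flasks share τ = k_d t = 2.20, with t the time of 2.0 h.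

In our reckoning of two consecutive first-order steps at fixed τ, target stays near Λ times the substrate left when Λ is far below one, so it grows with catalyst. When Λ is far above one, target sinks towards the charge times exp(−τ). The two consecutive first-order steps join these ends, and at this τ the crest stands close to Λ equal to one, at 38.2 mM, with a height near 0.0731 M.

Was one number enough? Along this row τ is shared, but alpha's reading at 60.0 min gives a smaller constant per unit of catalyst than epsilon's, which puts the crest at 56.9 mM. That is still between alder and oak, so we keep the shape and hold the height more loosely.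

The forecast gives 0.036 M, 0.058 M, 0.068 M, 0.055 M, rises, then falls, and says “The maximum lies near 40 mM”; its elm value lies below our height.

The flask gives 0.0448 M, 0.0705 M, 0.0843 M, 0.0708 M: rises, then falls.

    substrate + free catalyst ⇌ catalyst intermediate A (K = 2.80 L mol⁻¹, k = 0.0210 L mol⁻¹ s⁻¹)
    partner + catalyst intermediate A → catalyst intermediate B (k = 0.160 L mol⁻¹ s⁻¹)
    catalyst intermediate B ⇌ released group + catalyst intermediate C (K = 0.370 M, k = 0.00760 s⁻¹)
    catalyst intermediate C ⇌ free catalyst + target (K = 0.680 M, k = 0.00500 s⁻¹)
    target ⇌ isomer of the product (K = 18.0, k = 3.10 × 10⁻⁴ s⁻¹)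
    partner → decomposed reagent (k = 9.80 × 10⁻⁶ s⁻¹)

The row turns at 39 mM. Λ also reckons the substrate left at 2.0 h as exp(−Λτ). For elm this gives 10.0% and the flask holds 9.19%; for ash it gives 56.2% and the flask holds 60.8%.

The runs were computed for substances that don't exist.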